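## Retrosynthetic overview
1. The last operation frees the two 4-OH groups by cleaving the central O–CH3 of each 3,4,5-trimethoxyphenyl ring in the hexamethyl ether diol.
2. The key disconnection is the two primary C–O bonds (C9–OH and C9'–OH). Both go back to the =CH2 termini of 2,3-bis(3,4,5-trimethoxybenzyl)buta-1,3-diene, so the forward step is a twofold enantioselective anti-Markovnikov hydration that also sets C8 and C8'.
3. The diene goes back to doubly allyl-metalated 2,3-dimethylbuta-1,3-diene (the C4 core) and two molecules of 5-bromo-1,2,3-trimethoxybenzene (two C7–aryl couplings).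
4. No ring is formed in the route; both arene rings are bought.

Assumption: the Ph-BPE antipode written in step 2 is taken to give (R) at C8, while the DTBM-SEGPHOS enantiomer that gives (R) at C8' is chosen by trial; because the step is new, each new centre is checked on 8 in the first run, and Ph-BPE can be swapped for its mirror image independently of the other ligand.

## Route

**Step 1**
Reactants: 1 2,3-dimethylbuta-1,3-diene; 2 5-bromo-1,2,3-trimethoxybenzene (2.1 equiv)
Product: 5 2,3-bis(3,4,5-trimethoxybenzyl)buta-1,3-diene, via dipotassium dianion 3 (not isolated), via bis(chlorozinc) reagent 4 (not isolated)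
Conditions: n-BuLi/KOt-Bu (2.2 equiv each), hexane, 0 °C to rt; ZnCl2 (4.4 equiv), THF, −40 to 0 °C; 2, Pd(OAc)2 (2 mol %), SPhos (4 mol %), THF, 40 °C; aqueous work-up
Reagents that add atoms: potassium tert-butoxide CC(C)(C)[O-].[K+] (K of 3 only); zinc chloride Cl[Zn]Cl (ZnCl of 4 only); no reagent atom stays in 5
Why: Lochmann–Schlosser double allylic metalation gives the cross-conjugated dianion, whose 2-substituted allyl termini are degenerate, so after K-to-Zn exchange a twofold Negishi allyl–aryl coupling can give only one regioisomer; no stereocentre is formed.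

**Step 2**
Reactants: 5 2,3-bis(3,4,5-trimethoxybenzyl)buta-1,3-diene
Product: 8 (2R,3R)-2,3-bis(3,4,5-trimethoxybenzyl)butane-1,4-diol, via (R)-homoallyl boronate 6 (not isolated), via (R,R)-bis(boronate) 7 (not isolated)
Conditions: (i) CuCl (5 mol %), (S,S)-Ph-BPE (5.5 mol %), NaOt-Bu (10 mol %), B2pin2 (1.05 equiv), MeOH (2 equiv), THF, −20 to 0 °C; (ii) premixed CuCl/NaOt-Bu/DTBM-SEGPHOS (5/10/5.5 mol %, whichever ligand enantiomer leads to 7), HBpin (3 equiv), 40 °C; (iii) 3 M NaOH, 30% H2O2, 0 °C to rt
Reagents that add atoms: hydrogen peroxide OO (both new O atoms of 8); bis(pinacolato)diboron CC1(C)OB(OC1(C)C)B1OC(C)(C)C(C)(C)O1 (Bpin of 6); pinacolborane B1OC(C)(C)C(C)(C)O1 (second Bpin of 7)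
Why: Proposed new method: a one-flask Cu–B/Cu–H relay that amounts to a twofold enantioselective anti-Markovnikov hydration of a 2,3-disubstituted 1,3-diene; (i) L*Cu–Bpin adds with B on a terminal CH2, the allylcopper relaxes to its primary σ-form, and MeOH protonates it at the γ-carbon through a closed SE2' transition state in the Ph-BPE pocket, which sets C8 and leaves the isolated 1,1-disubstituted alkene of 6; (ii) that alkene cannot be borylcuprated in the needed sense because this would require a tertiary alkylcopper, so the copper nucleophile is switched to DTBM-SEGPHOS–CuH, the only species present that hydrocuprates unactivated alkenes, which adds syn with H on the fully substituted carbon and Cu on CH2, sets C8' under catalyst control by distinguishing CH2Ar from the branched CH(CH2Ar)CH2Bpin group, and gives 7 by σ-bond metathesis with HBpin; (iii) hydroperoxide-induced 1,2-migration from boron to oxygen then makes both C–O bonds without touching C8 or C8'; heterochiral errors end up as the separable meso diol, so the ee of 8 is amplified (Horeau effect); the closest known reaction types are Cu-catalysed enantioselective 1,2-protoboration of 2-monosubstituted 1,3-dienes and CuH-catalysed anti-Markovnikov hydroboration or hydroamination of 1,1-disubstituted alkenes, and neither has been shown on a 2,3-disubstituted diene or run in relay.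

**Step 3**
Reactants: 8 (2R,3R)-2,3-bis(3,4,5-trimethoxybenzyl)butane-1,4-diol
Product: 10 (2R,3R)-2,3-bis(4-hydroxy-3,5-dimethoxybenzyl)butane-1,4-diol = 5,5'-dimethoxysecoisolariciresinol, via disodium bis(phenolate) 9 (not isolated)
Conditions: EtSNa (8 equiv), degassed DMF, 120 °C, N2; then 1 M HCl
Reagents that add atoms: sodium ethanethiolate CC[S-].[Na+] (Na of 9 only); no reagent atom other than H stays in 10
Why: SN2 O-demethylation by a soft thiolate attacks the central methoxy group, which its two neighbours twist out of the ring plane, and it stops after one cleavage per ring because the resulting phenolate ring is a poor leaving group for a second one; C8 and C8' carry no acidic H and are untouched.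

## Compound list
1 | 2,3-dimethylbuta-1,3-diene | CC(=C)C(C)=C | starting material
2 | 5-bromo-1,2,3-trimethoxybenzene | COc1cc(Br)cc(OC)c1OC | starting material
3 | (2,3-dimethylidenebutane-1,4-diyl)dipotassium, the cross-conjugated dianion of 1 | [K]CC(=C)C(=C)C[K] | intermediate
4 | (2,3-dimethylidenebutane-1,4-diyl)bis(chlorozinc) | Cl[Zn]CC(=C)C(=C)C[Zn]Cl | intermediate
5 | 2,3-bis(3,4,5-trimethoxybenzyl)buta-1,3-diene | C=C(Cc1cc(OC)c(OC)c(OC)c1)C(=C)Cc1cc(OC)c(OC)c(OC)c1 | intermediate
6 | pinacol [(2R)-2,3-bis(3,4,5-trimethoxybenzyl)but-3-en-1-yl]boronate | COc1cc(C[C@@H](CB2OC(C)(C)C(C)(C)O2)C(=C)Cc2cc(OC)c(OC)c(OC)c2)cc(OC)c1OC | intermediate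
7 | bis(pinacol) [(2R,3R)-2,3-bis(3,4,5-trimethoxybenzyl)butane-1,4-diyl]diboronate | COc1cc(C[C@@H](CB2OC(C)(C)C(C)(C)O2)[C@H](CB2OC(C)(C)C(C)(C)O2)Cc2cc(OC)c(OC)c(OC)c2)cc(OC)c1OC | intermediate
8 | (2R,3R)-2,3-bis(3,4,5-trimethoxybenzyl)butane-1,4-diol | COc1cc(C[C@@H](CO)[C@H](CO)Cc2cc(OC)c(OC)c(OC)c2)cc(OC)c1OC | intermediate
9 | disodium bis(phenolate) of 10 | [Na+].[Na+].COc1cc(C[C@@H](CO)[C@H](CO)Cc2cc(OC)c([O-])c(OC)c2)cc(OC)c1[O-] | intermediate
10 | (2R,3R)-2,3-bis(4-hydroxy-3,5-dimethoxybenzyl)butane-1,4-diol (5,5'-dimethoxysecoisolariciresinol) | COc1cc(C[C@@H](CO)[C@H](CO)Cc2cc(OC)c(O)c(OC)c2)cc(OC)c1O | target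

## Step count and risks
Total steps: 3. Longest linear sequence: 3.

**Step 2 (the new step, highest risk).**
- Direct SE2 protonation would give 1,4-protoboration, that is a tetrasubstituted allyl boronate.
- Hydrocupration of the hindered alkene of 6 may be slow.
- Modest selectivity in either stage would show up as meso diol.

The fallback uses known chemistry (achiral hydroboration followed by classical resolution). It sets out from 5 and comes back at 8. Compound 5 is hydroborated twice with 9-BBN in THF to give the bis(9-borabicyclo[3.3.1]nonan-9-yl) adduct F3. NaOH/H2O2 oxidises this to 2,3-bis(3,4,5-trimethoxybenzyl)butane-1,4-diol as the racemate plus meso form F4. Esterification with (S)-2-methoxy-2-phenylacetic acid (DCC, DMAP) gives the mixture of diastereomeric bis-esters F5. The (2R,3R) bis[(S)-2-methoxy-2-phenylacetate] F6 is separated from this mixture by chromatography and crystallisation. LiOH in THF/water then releases 8.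

**Step 1.**
- Butyllithium may add to or polymerise 1 instead of metalating it.
- Dimetalation may be incomplete.
- The second coupling may fail, giving the mono-arylated diene.

The fallback builds the C8–C8' bond instead of buying it. It sets out from 2 and comes back at 5. Compound 2 and Mg in THF give 3,4,5-trimethoxyphenylmagnesium bromide F1. CuI-catalysed allylation of F1 with 2,3-dibromopropene gives 5-(2-bromoprop-2-en-1-yl)-1,2,3-trimethoxybenzene F2. Nickel-catalysed reductive homocoupling of this vinyl bromide (NiCl2(PPh3)2, Zn, Et4NI, THF, 50 °C) gives 5.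

**Step 3.**
- Some attack may occur at an outer methoxy group on one of the two rings.
- The hot phenolate may be oxidised by air.

The fallback uses Lewis-acid cleavage, directed by the higher basicity of the twisted central oxygen, on the O-protected diol. It sets out from 8 and comes back at 10. Ac2O/pyridine gives the (2R,3R) diacetate F7. AlCl3 in CH2Cl2 (0 °C to rt) removes only the central methyl of each ring to give the (2R,3R) bis(4-hydroxy-3,5-dimethoxybenzyl) diacetate F8. K2CO3/MeOH then gives 10.

## Further compounds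
F1 | step 1 | 3,4,5-trimethoxyphenylmagnesium bromide | COc1cc([Mg]Br)cc(OC)c1OC
F2 | step 1 | 5-(2-bromoprop-2-en-1-yl)-1,2,3-trimethoxybenzene | C=C(Br)Cc1cc(OC)c(OC)c(OC)c1
F3 | step 2 | 9,9'-[2,3-bis(3,4,5-trimethoxybenzyl)butane-1,4-diyl]bis(9-borabicyclo[3.3.1]nonane), stereoisomer mixture | COc1cc(CC(CB2C3CCCC2CCC3)C(CB2C3CCCC2CCC3)Cc2cc(OC)c(OC)c(OC)c2)cc(OC)c1OC
F4 | step 2 | 2,3-bis(3,4,5-trimethoxybenzyl)butane-1,4-diol, racemate plus meso form | COc1cc(CC(CO)C(CO)Cc2cc(OC)c(OC)c(OC)c2)cc(OC)c1OC
F5 | step 2 | bis[(S)-2-methoxy-2-phenylacetate] of F4, diastereomer mixture | COc1cc(CC(COC(=O)[C@@H](OC)c2ccccc2)C(COC(=O)[C@@H](OC)c2ccccc2)Cc2cc(OC)c(OC)c(OC)c2)cc(OC)c1OC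
F6 | step 2 | (2R,3R)-2,3-bis(3,4,5-trimethoxybenzyl)butane-1,4-diyl bis[(S)-2-methoxy-2-phenylacetate] | COc1cc(C[C@@H](COC(=O)[C@@H](OC)c2ccccc2)[C@H](COC(=O)[C@@H](OC)c2ccccc2)Cc2cc(OC)c(OC)c(OC)c2)cc(OC)c1OC
F7 | step 3 | (2R,3R)-2,3-bis(3,4,5-trimethoxybenzyl)butane-1,4-diyl diacetate | COc1cc(C[C@@H](COC(C)=O)[C@H](COC(C)=O)Cc2cc(OC)c(OC)c(OC)c2)cc(OC)c1OC
F8 | step 3 | (2R,3R)-2,3-bis(4-hydroxy-3,5-dimethoxybenzyl)butane-1,4-diyl diacetate | COc1cc(C[C@@H](COC(C)=O)[C@H](COC(C)=O)Cc2cc(OC)c(O)c(OC)c2)cc(OC)c1O
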